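**Retrosynthetic overview**

1. The oxolane is numbered O1, C2 (ring A), C3 and C4 (methyls), C5 (ring B). C5 is benzylic to ring B and para to the ring B ether oxygen, so a C5 cation is an O-alkyl quinone methide; O1–C5 is therefore cut last, back to an open-chain C2 alcohol with a C5 methylene.
2. Rings A and C and the side-chain carbinol carry pivalates, so only ring B can be oxidised. The C5–ring B bond comes from a B-alkyl Suzuki coupling of the 9-BBN adduct of a C4=C5 alkene, with C4 set by substrate-controlled hydroboration.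
3. C2–C3 and both of these centres come from a catalytic enantioselective syn-2-methylcrotylboration of O-pivaloylvanillin.
4. Side-chain aryl bromide: Cβ–O by Mitsunobu inversion of methyl (S)-lactate with 4-bromo-2-methoxyphenol, Cα–ring C by Weinreb ketone synthesis, Cα by chelation-controlled reduction (Cα = carbinol carbon on ring C, Cβ = methyl-bearing ether carbon).
5. Ring order: the oxolane is the only ring formed (step 14); LiAlH4 then removes the three pivalates.

Key step: step 14

Numbering remark: the oxolane numbers C2–C5 are also used for the same carbons in the open-chain intermediates.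
Assumption: the (S)-enantiomer of the TRIP phosphoric acid is taken to direct the allyl group to the Si face of an aryl aldehyde, the mirror image of the Re-face preference of the (R)-catalyst.

**Route**

Step 1
Reactants: 1 isoprene; 2 catecholborane; 3 pinacol
Product: 5 (Z)-4,4,5,5-tetramethyl-2-(2-methylbut-2-en-1-yl)-1,3,2-dioxaborolane, via catechol allylboronate 4 (not isolated)
Conditions: Pd(PPh3)4 (2 mol %), toluene, rt; then pinacol, rt
Reagents that add atoms: none
Why: Palladium-catalysed 1,4-hydroboration of a 1,3-diene should pass through an anti π-allyl intermediate from the s-cis diene, placing boron on the CH2 next to the methyl-bearing carbon with Z geometry (CH2B cis to the terminal methyl), and transesterification with pinacol gives the stable allylboronate.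

Step 2
Reactants: 6 vanillin
Product: 7 4-formyl-2-methoxyphenyl pivalate
Conditions: PivCl, Et3N, DMAP (cat.), CH2Cl2, 0 °C → rt
Reagents that add atoms: pivaloyl chloride, CC(C)(C)C(=O)Cl
Why: DMAP-catalysed O-acylation of the phenol installs the acyloxy group that later deactivates ring A towards DDQ.

Step 3
Reactants: 7 4-formyl-2-methoxyphenyl pivalate; 5 (Z)-2-methylcrotyl pinacol boronate
Product: 9 4-[(1S,2R)-1-hydroxy-2,3-dimethylbut-3-en-1-yl]-2-methoxyphenyl pivalate, via pinacol borate ester 8 (not isolated)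
Conditions: (S)-TRIP phosphoric acid [(S)-3,3'-bis(2,4,6-triisopropylphenyl)-1,1'-binaphthyl-2,2'-diyl hydrogen phosphate] (5 mol %), 4 Å MS, toluene, −30 → 0 °C; then aq. NaHCO3
Reagents that add atoms: none
Why: Chiral-phosphoric-acid-catalysed allylboration runs through a closed Zimmerman–Traxler chair in which the Z boronate holds its γ-methyl axial, so the C3 methyl and C2 oxygen should end syn, and the (S)-catalyst should expose the Si face of the aldehyde, giving (1S,2R).

Step 4
Reactants: 9 homoallylic alcohol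
Product: 10 4-[(1S,2R)-2,3-dimethyl-1-(triethylsilyloxy)but-3-en-1-yl]-2-methoxyphenyl pivalate
Conditions: TESOTf, 2,6-lutidine, CH2Cl2, −78 → 0 °C
Reagents that add atoms: triethylsilyl triflate, CC[Si](CC)(CC)OS(=O)(=O)C(F)(F)F
Why: Silylation of the hindered secondary alcohol with a silyl triflate masks the O–H for the hydroboration and enlarges the group that directs it.

Step 5
Reactants: 11 4-bromo-2-methoxyphenol
Product: 12 (4-bromo-2-methoxyphenoxy)(tert-butyl)dimethylsilane
Conditions: TBSCl, imidazole, DMF, rt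
Reagents that add atoms: tert-butyldimethylsilyl chloride, CC(C)(C)[Si](C)(C)Cl
Why: Silyl ether formation protects the ring C phenol in a form that tolerates Grignard formation and is later removable without touching the aryl bromide.

Step 6
Reactants: 11 4-bromo-2-methoxyphenol; 13 methyl (S)-lactate
Product: 14 methyl (R)-2-(4-bromo-2-methoxyphenoxy)propanoate
Conditions: PPh3, DIAD, THF, 0 °C → rt
Reagents that add atoms: none
Why: Mitsunobu etherification displaces the activated lactate oxygen by the phenoxide in an SN2 step, inverting the centre from S to R and so setting Cβ.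

Step 7
Reactants: 14 methyl (R)-2-(4-bromo-2-methoxyphenoxy)propanoate
Product: 15 (R)-2-(4-bromo-2-methoxyphenoxy)-N-methoxy-N-methylpropanamide
Conditions: MeNHOMe·HCl, iPrMgCl, THF, −20 → 0 °C
Reagents that add atoms: N,O-dimethylhydroxylamine hydrochloride, CNOC.Cl
Why: Weinreb amide formation from the ester with the chloromagnesium amide proceeds at low temperature, where the α-aryloxy centre should not enolise and iPrMgCl does not exchange with the aryl bromide.

Step 8
Reactants: 12 silyl-protected aryl bromide; 15 Weinreb amide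
Product: 17 (R)-2-(4-bromo-2-methoxyphenoxy)-1-[4-(tert-butyldimethylsilyloxy)-3-methoxyphenyl]propan-1-one, via aryl Grignard reagent 16 (not isolated)
Conditions: Mg, THF, 40 °C; then 15, THF, −20 → 0 °C; aq. NH4Cl
Reagents that add atoms: none
Why: In the Weinreb ketone synthesis the chelated tetrahedral adduct stops over-addition and keeps the ketone masked until work-up, so Cβ stays R, and an aryl Grignard reagent does not exchange with the ring B bromide.

Step 9
Reactants: 17 α-aryloxy ketone
Product: 18 (1S,2R)-2-(4-bromo-2-methoxyphenoxy)-1-[4-(tert-butyldimethylsilyloxy)-3-methoxyphenyl]propan-1-ol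
Conditions: Zn(BH4)2, Et2O, −30 → 0 °C; aq. NH4Cl
Reagents that add atoms: none
Why: Chelation-controlled (Cram-chelate) hydride reduction, with zinc bridging the carbonyl oxygen and the guaiacyl ether oxygens, delivers hydride past the small hydrogen on Cβ and should give the 1,2-anti (erythro) alcohol, Cα = S.

Step 10
Reactants: 18 erythro alcohol
Product: 19 4-[(1S,2R)-2-(4-bromo-2-methoxyphenoxy)-1-hydroxypropyl]-2-methoxyphenol
Conditions: TBAF, AcOH, THF, 0 °C
Reagents that add atoms: none
Why: Buffered fluoride desilylation cleaves the aryl silyl ether quickly, and the acetic acid keeps the para-hydroxybenzyl alcohol from ionising to a quinone methide.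

Step 11
Reactants: 19 phenol alcohol
Product: 20 4-[(1S,2R)-2-(4-bromo-2-methoxyphenoxy)-1-(pivaloyloxy)propyl]-2-methoxyphenyl pivalate
Conditions: PivCl, DMAP, pyridine, CH2Cl2, 0 → 40 °C
Reagents that add atoms: pivaloyl chloride, CC(C)(C)C(=O)Cl
Why: DMAP-catalysed acylation esterifies the phenol and the benzylic alcohol in one operation, which deactivates ring C and the Cα–H bond towards DDQ.

Step 12
Reactants: 10 silyl ether alkene; 20 bis-pivalate aryl bromide
Product: 22 4-[(1S,2R,3R)-4-(3-methoxy-4-{[(1S,2R)-1-[3-methoxy-4-(pivaloyloxy)phenyl]-1-(pivaloyloxy)propan-2-yl]oxy}phenyl)-2,3-dimethyl-1-(triethylsilyloxy)butyl]-2-methoxyphenyl pivalate, via B-alkyl-9-BBN adduct 21 (not isolated)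
Conditions: 9-BBN dimer, THF, rt → 40 °C; then 20, Pd(OAc)2, SPhos, aq. K3PO4, THF, 60 °C
Reagents that add atoms: none
Why: Hydroboration followed by B-alkyl Suzuki–Miyaura coupling: 9-BBN should add to the 1,1-disubstituted alkene anti to the large CH(OTES)Ar group on C3 with the C3–H eclipsing the double bond (allylic-strain-controlled 1,2-induction), which sets C4 as R with the two methyls anti in the zigzag (cis in the later ring), and the primary alkyl group then transfers to the aryl bromide without touching C4.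

Step 13
Reactants: 22 silyl ether
Product: 23 4-[(1S,2R,3R)-1-hydroxy-4-(3-methoxy-4-{[(1S,2R)-1-[3-methoxy-4-(pivaloyloxy)phenyl]-1-(pivaloyloxy)propan-2-yl]oxy}phenyl)-2,3-dimethylbutyl]-2-methoxyphenyl pivalate
Conditions: HF·pyridine, pyridine, THF, 0 °C → rt
Reagents that add atoms: none
Why: Fluoride-mediated desilylation under buffered, weakly acidic conditions frees the C2 hydroxyl while the three pivalates and the benzylic C–O bonds of the deactivated rings stay intact.

Step 14
Reactants: 23 open-chain C2 alcohol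
Product: 25 tris-pivalate of the target with the (2S,3R,4S,5S)-oxolane, via para-alkoxybenzyl cation 24 (not isolated)
Conditions: DDQ (1.2 equiv), 4 Å MS, CH2Cl2, 0 °C → rt; aq. NaHCO3
Reagents that add atoms: none
Why: DDQ forms a charge-transfer complex with the dialkoxy ring B and abstracts hydride from the C5 methylene, giving cation 24 (the O-alkyl counterpart of a lignan quinone methide) paired with the hydroquinone anion, and the C2 hydroxyl adds to it to form O1–C5. The closest known reaction type is the DDQ-mediated intramolecular benzylic C–H etherification of electron-rich arylalkanols to 2-aryl cyclic ethers. The oxolane closes in a 5-exo-trig mode, the attacked carbon being joined to ring B by the exocyclic quinoid double bond. The new C5 centre is controlled by allylic 1,3-strain in 24: the C4–H bond eclipses the quinoid plane, the tether reaches C5 from the face of C3, and ring B should therefore end trans to the C4 methyl (5S), while reversible ionisation of this one benzylic ether by the acidic hydroquinone should drain any all-cis epimer to the same isomer. The step needs site selectivity for C5 over the benzylic C–H bonds at C2 and Cα, and the pivalates secure it by leaving rings A and C without a para donor while ring B keeps its para alkyl ether; C2, C3 and C4 are not touched, so the cis C2-aryl centre passes through unchanged.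

Step 15
Reactants: 25 tris-pivalate
Product: 26 target, (1S,2R)-1-(4-hydroxy-3-methoxyphenyl)-2-{4-[(2S,3S,4R,5S)-5-(4-hydroxy-3-methoxyphenyl)-3,4-dimethyloxolan-2-yl]-2-methoxyphenoxy}propan-1-ol
Conditions: LiAlH4, THF, 0 °C → rt; aq. KNaC4H4O6 (potassium sodium tartrate)
Reagents that add atoms: none
Why: Hydride reduction of the three esters releases both phenols and the Cα alcohol, and the neutral tartrate work-up avoids acid that could epimerise the cis C2-aryl centre through a quinone methide.

**Compound list**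

1 | isoprene (2-methylbuta-1,3-diene) | C=CC(C)=C | starting material
2 | catecholborane (1,3,2-benzodioxaborole) | B1Oc2ccccc2O1 | starting material
3 | pinacol (2,3-dimethylbutane-2,3-diol) | CC(C)(O)C(C)(C)O | starting material
4 | 2-[(Z)-2-methylbut-2-en-1-yl]-1,3,2-benzodioxaborole | C/C=C(C)\CB1Oc2ccccc2O1 | intermediate
5 | (Z)-4,4,5,5-tetramethyl-2-(2-methylbut-2-en-1-yl)-1,3,2-dioxaborolane | C/C=C(C)\CB1OC(C)(C)C(C)(C)O1 | intermediate
6 | vanillin | COc1cc(C=O)ccc1O | starting material
7 | 4-formyl-2-methoxyphenyl pivalate | COc1cc(C=O)ccc1OC(=O)C(C)(C)C | intermediate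
8 | pinacol borate ester of 9, (1S,2R) | COc1cc([C@@H](OB2OC(C)(C)C(C)(C)O2)[C@H](C)C(C)=C)ccc1OC(=O)C(C)(C)C | intermediate
9 | 4-[(1S,2R)-1-hydroxy-2,3-dimethylbut-3-en-1-yl]-2-methoxyphenyl pivalate | COc1cc([C@@H](O)[C@H](C)C(C)=C)ccc1OC(=O)C(C)(C)C | intermediate
10 | 4-[(1S,2R)-2,3-dimethyl-1-(triethylsilyloxy)but-3-en-1-yl]-2-methoxyphenyl pivalate | COc1cc([C@@H](O[Si](CC)(CC)CC)[C@H](C)C(C)=C)ccc1OC(=O)C(C)(C)C | intermediate
11 | 4-bromo-2-methoxyphenol | COc1cc(Br)ccc1O | starting material
12 | (4-bromo-2-methoxyphenoxy)(tert-butyl)dimethylsilane | COc1cc(Br)ccc1O[Si](C)(C)C(C)(C)C | intermediate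
13 | methyl (S)-lactate | C[C@H](O)C(=O)OC | starting material
14 | methyl (R)-2-(4-bromo-2-methoxyphenoxy)propanoate | COc1cc(Br)ccc1O[C@H](C)C(=O)OC | intermediate
15 | (R)-2-(4-bromo-2-methoxyphenoxy)-N-methoxy-N-methylpropanamide | COc1cc(Br)ccc1O[C@H](C)C(=O)N(C)OC | intermediate
16 | [4-(tert-butyldimethylsilyloxy)-3-methoxyphenyl]magnesium bromide | COc1cc([Mg]Br)ccc1O[Si](C)(C)C(C)(C)C | intermediate
17 | (R)-2-(4-bromo-2-methoxyphenoxy)-1-[4-(tert-butyldimethylsilyloxy)-3-methoxyphenyl]propan-1-one | COc1cc(Br)ccc1O[C@H](C)C(=O)c1ccc(O[Si](C)(C)C(C)(C)C)c(OC)c1 | intermediate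
18 | (1S,2R)-2-(4-bromo-2-methoxyphenoxy)-1-[4-(tert-butyldimethylsilyloxy)-3-methoxyphenyl]propan-1-ol | COc1cc(Br)ccc1O[C@H](C)[C@@H](O)c1ccc(O[Si](C)(C)C(C)(C)C)c(OC)c1 | intermediate
19 | 4-[(1S,2R)-2-(4-bromo-2-methoxyphenoxy)-1-hydroxypropyl]-2-methoxyphenol | COc1cc(Br)ccc1O[C@H](C)[C@@H](O)c1ccc(O)c(OC)c1 | intermediate
20 | 4-[(1S,2R)-2-(4-bromo-2-methoxyphenoxy)-1-(pivaloyloxy)propyl]-2-methoxyphenyl pivalate | COc1cc(Br)ccc1O[C@H](C)[C@@H](OC(=O)C(C)(C)C)c1ccc(OC(=O)C(C)(C)C)c(OC)c1 | intermediate
21 | 4-[(1S,2R,3R)-4-(9-borabicyclo[3.3.1]nonan-9-yl)-2,3-dimethyl-1-(triethylsilyloxy)butyl]-2-methoxyphenyl pivalate | COc1cc([C@@H](O[Si](CC)(CC)CC)[C@H](C)[C@H](C)CB2C3CCCC2CCC3)ccc1OC(=O)C(C)(C)C | intermediate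
22 | triethylsilyl ether of 23, chain (1S,2R,3R), side chain (1S,2R) | COc1cc([C@@H](O[Si](CC)(CC)CC)[C@H](C)[C@H](C)Cc2ccc(O[C@H](C)[C@@H](OC(=O)C(C)(C)C)c3ccc(OC(=O)C(C)(C)C)c(OC)c3)c(OC)c2)ccc1OC(=O)C(C)(C)C | intermediate
23 | open-chain C2 alcohol: 1-(ring A aryl)-2,3-dimethyl-4-(ring B aryl)butan-1-ol (1S,2R,3R) with three pivalates, side chain (1S,2R) | COc1cc([C@@H](O)[C@H](C)[C@H](C)Cc2ccc(O[C@H](C)[C@@H](OC(=O)C(C)(C)C)c3ccc(OC(=O)C(C)(C)C)c(OC)c3)c(OC)c2)ccc1OC(=O)C(C)(C)C | intermediate
24 | C5 para-alkoxybenzyl cation of 23 | COc1cc([C@@H](O)[C@H](C)[C@H](C)[CH+]c2ccc(O[C@H](C)[C@@H](OC(=O)C(C)(C)C)c3ccc(OC(=O)C(C)(C)C)c(OC)c3)c(OC)c2)ccc1OC(=O)C(C)(C)C | intermediate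
25 | tris-pivalate of the target, oxolane C2 S, C3 R, C4 S, C5 S (numbering used here) | COc1cc([C@H]2O[C@H](c3ccc(O[C@H](C)[C@@H](OC(=O)C(C)(C)C)c4ccc(OC(=O)C(C)(C)C)c(OC)c4)c(OC)c3)[C@@H](C)[C@H]2C)ccc1OC(=O)C(C)(C)C | intermediate
26 | CNP0171079.3, (1S,2R)-1-(4-hydroxy-3-methoxyphenyl)-2-{4-[(2S,3S,4R,5S)-5-(4-hydroxy-3-methoxyphenyl)-3,4-dimethyloxolan-2-yl]-2-methoxyphenoxy}propan-1-ol | COc1cc([C@H]2O[C@H](c3ccc(O[C@H](C)[C@@H](O)c4ccc(O)c(OC)c4)c(OC)c3)[C@@H](C)[C@H]2C)ccc1O | target

**Step count and risks**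

Total steps: 15. Longest linear sequence: 10 steps (steps 6, 7, 8, 9, 10, 11, 12, 13, 14, 15).

Steps most likely to fail:

1. Step 14. The oxolane product still carries a C5–H that is benzylic, para to the ether oxygen and now α to O1, so a second hydride abstraction (over-oxidation to the ring-opened ketone) may compete. Cation 24 may also lose the C4 proton to a styrene, or close with incomplete facial control. The fallback sets out from 23 and comes back at 25. Compound 23 is treated with excess DDQ in CH2Cl2/H2O so that all cationic material, including any oxolane formed, is drained to the C5 ketone, hydroxy ketone F1 (in equilibrium with its cyclic hemiketal). NaBH4 in MeOH/THF at 0 °C reduces the ketone without touching the pivalates to the 1,4-diol F2 as a mixture of C5 epimers. Catalytic camphorsulfonic acid in CH2Cl2 at 0 °C then ionises only the ring B carbinol (SN1 cyclodehydration, C2 retained) and closes O1–C5 under thermodynamic control to 25.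

2. Step 12. The hydroboration may show insufficient facial selectivity at C4, oxidative addition into the electron-rich bromide may be slow, or the aqueous base may hydrolyse aryl pivalates. The fallback sets out from 10 and comes back at 22. Compound 10 is hydroborated with 9-BBN to 21 as before and oxidised with H2O2 in pH 7 phosphate buffer to the primary alcohol F3, from which a minor C4 epimer can be removed by chromatography. I2, PPh3 and imidazole (Appel-type iodination) give the primary iodide F4. Zn dust with LiCl in THF inserts to the alkylzinc iodide F5, and a Negishi coupling with 20 (Pd(OAc)2, SPhos, THF, rt → 50 °C) under anhydrous, base-free conditions gives 22.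

3. Step 3. Enantio- or syn-selectivity may erode if the slow-reacting Z boronate lets the uncatalysed racemic pathway compete, or if 5 from step 1 carries E or regioisomeric allylboronate. The fallback sets out from 7 and comes back at 10. An Evans syn-aldol reaction of 7 with (S)-4-benzyl-3-propionyloxazolidin-2-one (Bu2BOTf, iPr2NEt, CH2Cl2, −78 → 0 °C) gives the (2S,3S) aldol adduct F6. TESOTf and 2,6-lutidine give its silyl ether F7. LiSEt (from EtSH and n-BuLi, THF, 0 °C) cleaves the auxiliary to the S-ethyl thioester F8, and Me2CuLi (Et2O, −78 °C) converts it into the methyl ketone F9 without attacking the aryl pivalate. Non-basic Lombardo methylenation (Zn, CH2Br2, TiCl4, THF/CH2Cl2) gives 10.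

**Further compounds**

F1 | step 14 | C5 ketone of 23 (4-oxo compound, chain centres as in 23) | COc1cc([C@@H](O)[C@H](C)[C@H](C)C(=O)c2ccc(O[C@H](C)[C@@H](OC(=O)C(C)(C)C)c3ccc(OC(=O)C(C)(C)C)c(OC)c3)c(OC)c2)ccc1OC(=O)C(C)(C)C
F2 | step 14 | 1,4-diol from F1 (C5 carbinol as epimer mixture, other centres as in 23) | COc1cc([C@@H](O)[C@H](C)[C@H](C)C(O)c2ccc(O[C@H](C)[C@@H](OC(=O)C(C)(C)C)c3ccc(OC(=O)C(C)(C)C)c(OC)c3)c(OC)c2)ccc1OC(=O)C(C)(C)C
F3 | step 12 | 4-[(1S,2R,3S)-4-hydroxy-2,3-dimethyl-1-(triethylsilyloxy)butyl]-2-methoxyphenyl pivalate | COc1cc([C@@H](O[Si](CC)(CC)CC)[C@H](C)[C@H](C)CO)ccc1OC(=O)C(C)(C)C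
F4 | step 12 | 4-[(1S,2R,3S)-4-iodo-2,3-dimethyl-1-(triethylsilyloxy)butyl]-2-methoxyphenyl pivalate | COc1cc([C@@H](O[Si](CC)(CC)CC)[C@H](C)[C@H](C)CI)ccc1OC(=O)C(C)(C)C
F5 | step 12 | alkylzinc iodide from F4 | COc1cc([C@@H](O[Si](CC)(CC)CC)[C@H](C)[C@H](C)C[Zn]I)ccc1OC(=O)C(C)(C)C
F6 | step 3 | (S)-4-benzyl-3-[(2S,3S)-3-hydroxy-3-(3-methoxy-4-pivaloyloxyphenyl)-2-methylpropanoyl]oxazolidin-2-one | COc1cc([C@@H](O)[C@H](C)C(=O)N2[C@@H](Cc3ccccc3)COC2=O)ccc1OC(=O)C(C)(C)C
F7 | step 3 | triethylsilyl ether of F6 | COc1cc([C@@H](O[Si](CC)(CC)CC)[C@H](C)C(=O)N2[C@@H](Cc3ccccc3)COC2=O)ccc1OC(=O)C(C)(C)C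
F8 | step 3 | S-ethyl (2S,3S)-3-(3-methoxy-4-pivaloyloxyphenyl)-2-methyl-3-(triethylsilyloxy)propanethioate | COc1cc([C@@H](O[Si](CC)(CC)CC)[C@H](C)C(=O)SCC)ccc1OC(=O)C(C)(C)C
F9 | step 3 | 4-[(1S,2S)-2-methyl-3-oxo-1-(triethylsilyloxy)butyl]-2-methoxyphenyl pivalate | COc1cc([C@@H](O[Si](CC)(CC)CC)[C@H](C)C(C)=O)ccc1OC(=O)C(C)(C)C
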